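**Strategy.** Ring A is disconnected at C7–C8 and C5–C6. Its oxygens at C5 and C7 are 1,3-related along the chain C4a–C5–C6–C7–C8–C8a, so both carbons can come from ester carbonyls. O1, C8a, C4a and C4 already belong to ring C. The precursor is therefore a 2,3,5-trisubstituted 4-pyranone: methyl at the future C8, methyl ester at the future C5, and the MOM-protected ring B chromene in place. In one flask its lateral carbanion is acylated by methyl 5-methylhex-4-enoate, whose α-carbon carries the prenyl chain, and the resulting dianion closes onto the pyranone ester. This gives two C–C bonds, aromatic ring A and an unambiguous C6 prenyl position.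

Key step: step 10

Remark: isoflavone numbering (O1, C2 … C8a, primed ring B) is used for the target. Pyranone numbering (O1, C2 methyl, C3 ester, C4 ketone, C5 aryl, C6–H) is used for the monocyclic precursor. The tricarbonyl intermediates are drawn as keto tautomers; their central carbon is enolised and has no defined configuration. The target contains no stereocentre.

**Step 1**
Reactants: 1 5-bromosalicylaldehyde; 2 3-chloro-3-methylbut-1-yne
Product: 3 5-bromo-2-[(2-methylbut-3-yn-2-yl)oxy]benzaldehyde
Conditions: DBU, CuCl2·2H2O (1 mol %), MeCN, 0 → 20 °C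
Reagents that add atoms: none
Why: Copper-catalysed O-propargylation of a phenoxide by a tertiary propargylic chloride suits this acidic, electron-poor phenol and fixes which of the two later catechol oxygens becomes the chromene oxygen.

**Step 2**
Reactants: 3 5-bromo-2-[(2-methylbut-3-yn-2-yl)oxy]benzaldehyde
Product: 5 5-bromo-2-[(2-methylbut-3-yn-2-yl)oxy]phenol, via aryl formate 4 (not isolated)
Conditions: mCPBA, CH2Cl2, 0 → 20 °C; then K2CO3 (cat.), MeOH, 20 °C
Reagents that add atoms: mCPBA, O=C(OO)c1cccc(Cl)c1
Why: Baeyer–Villiger oxidation of an ortho-alkoxybenzaldehyde goes by aryl migration, the terminal alkyne is inert to the peracid (hence oxidation before the chromene alkene exists), and transesterification of the formate frees the future C3' oxygen.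

**Step 3**
Reactants: 5 5-bromo-2-[(2-methylbut-3-yn-2-yl)oxy]phenol
Product: 6 4-bromo-2-(methoxymethoxy)-1-[(2-methylbut-3-yn-2-yl)oxy]benzene
Conditions: MOMCl, i-Pr2NEt, CH2Cl2, 0 → 20 °C
Reagents that add atoms: chloromethyl methyl ether, COCCl
Why: This is a standard O-alkylation of a phenol, and the MOM ether is chosen because it tolerates heat, zerovalent palladium, hydroxide and lithium amides, that is, everything up to and including the annulation.

**Step 4**
Reactants: 6 4-bromo-2-(methoxymethoxy)-1-[(2-methylbut-3-yn-2-yl)oxy]benzene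
Product: 8 6-bromo-8-(methoxymethoxy)-2,2-dimethyl-2H-chromene, via ortho-allenylphenol 7 (not isolated)
Conditions: o-xylene, 145 °C
Reagents that add atoms: none
Why: Aromatic propargyl Claisen rearrangement to the only free ortho position gives 7, which closes by 1,5-hydrogen shift and oxa-6π electrocyclisation, the gem-dimethyl group accelerating the sigmatropic step.

**Step 5**
Reactants: 8 6-bromo-8-(methoxymethoxy)-2,2-dimethyl-2H-chromene
Product: 9 ethyl [8-(methoxymethoxy)-2,2-dimethyl-2H-chromen-6-yl]acetate
Conditions: BrZnCH2CO2Et, Pd2(dba)3 (2 mol %), XPhos (8 mol %), THF, 65 °C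
Reagents that add atoms: (2-ethoxy-2-oxoethyl)zinc bromide, CCOC(=O)C[Zn]Br
Why: Negishi-type cross-coupling of a Reformatsky reagent with an aryl bromide (ester α-arylation under neutral conditions) places the acetate carbon para to the chromene oxygen without touching the acetal or the alkene.

**Step 6**
Reactants: 9 ethyl [8-(methoxymethoxy)-2,2-dimethyl-2H-chromen-6-yl]acetate
Product: 10 [8-(methoxymethoxy)-2,2-dimethyl-2H-chromen-6-yl]acetic acid
Conditions: LiOH·H2O, THF–H2O, 20 °C; then cold 0.5 M HCl to pH 4
Reagents that add atoms: lithium hydroxide, [Li+].[OH-]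
Why: This is an ordinary ester saponification, with the acidification stopped at pH 4 in the cold so that the MOM acetal and the chromene never meet strong acid.

**Step 7**
Reactants: 10 [8-(methoxymethoxy)-2,2-dimethyl-2H-chromen-6-yl]acetic acid; 11 methyl acetoacetate
Product: 13 methyl 2-acetyl-4-[8-(methoxymethoxy)-2,2-dimethyl-2H-chromen-6-yl]-3-oxobutanoate, via acid chloride 12 (not isolated)
Conditions: Me2C=C(Cl)NMe2, CH2Cl2, 0 °C; then 11, MgCl2, pyridine, CH2Cl2, 0 → 20 °C
Reagents that add atoms: 1-chloro-N,N,2-trimethylprop-1-en-1-amine, CC(C)=C(Cl)N(C)C (supplies the chlorine of 12 only; none of its atoms remains in 13)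
Why: The α-chloroenamine makes the acid chloride without releasing HCl, so the MOM ether survives, and the chelated magnesium enolate of the β-keto ester is acylated on carbon (soft-enolisation C-acylation).

**Step 8**
Reactants: 13 methyl 2-acetyl-4-[8-(methoxymethoxy)-2,2-dimethyl-2H-chromen-6-yl]-3-oxobutanoate
Product: 15 methyl 5-[8-(methoxymethoxy)-2,2-dimethyl-2H-chromen-6-yl]-2-methyl-4-oxo-4H-pyran-3-carboxylate, via enaminone 14 (not isolated)
Conditions: Me2NCH(OMe)2 (1.1 equiv), toluene, 20 → 80 °C
Reagents that add atoms: N,N-dimethylformamide dimethyl acetal, COC(OC)N(C)C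
Why: Amide-acetal condensation at the aryl-activated CH2, then addition–elimination of the acetyl enol oxygen on the enaminone, is the closure that converts 2-hydroxydeoxybenzoins into isoflavones and 3-acyl-4-hydroxy-2-pyranones into fused 4-pyranones, and near-stoichiometric reagent spares the newly formed activated methyl group.

**Step 9**
Reactants: 16 2-methylbut-3-en-2-ol
Product: 18 methyl 5-methylhex-4-enoate, via ketene acetal 17 (not isolated)
Conditions: MeC(OMe)3 (excess), EtCO2H (cat.), 110 → 140 °C, MeOH distilled off
Reagents that add atoms: trimethyl orthoacetate, CC(OC)(OC)OC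
Why: In this Johnson–Claisen rearrangement, alcohol exchange and loss of methanol give 17, whose [3,3]-shift bonds the acetate carbon to the vinyl terminus and leaves a dimethyl-substituted alkene with no geometry to control.

**Step 10**
Reactants: 15 methyl 5-[8-(methoxymethoxy)-2,2-dimethyl-2H-chromen-6-yl]-2-methyl-4-oxo-4H-pyran-3-carboxylate; 18 methyl 5-methylhex-4-enoate
Product: 20 3'-O-MOM gancaonin H (5,7-dihydroxy-3-[8-(methoxymethoxy)-2,2-dimethyl-2H-chromen-6-yl]-6-(3-methylbut-2-en-1-yl)-4H-chromen-4-one), via keto ester 19 (not isolated)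
Conditions: 15 added to LiN(i-Pr)2 (1.05 equiv), THF, −78 °C; 18 (1.3 equiv), −78 → 0 °C; LiN(i-Pr)2 (3.5 equiv), −78 → 20 °C; AcOH
Reagents that add atoms: none
Why: The amide deprotonates the C2 methyl group of 15, which is vinylogously activated by the C4 ketone and the C3 ester, and since no free base remains when 18 arrives, 18 acts as acyl donor and not as enolate, so a Claisen condensation at the exocyclic carbon forms C7–C8 and the released methoxide holds 19 as its stabilised C8 enolate. The second charge of amide removes a proton from the only α-position left, the prenyl-bearing CH2 (future C6), and this dianion attacks the adjacent C3 ester in a Dieckmann condensation, a 6-(enolendo)-exo-trig closure that forms C5–C6; loss of methoxide and double enolisation give aromatic ring A as its dilithium salt, an irreversible sink. The closest known reaction types are the tandem Claisen–Dieckmann benzannulation of lateral carbanions of ortho-methyl aromatic esters (Staunton–Weinreb-type annulation) and terminal-carbon reactions of β-diketone dianions. No stereocentre is formed. Regiochemistry follows from connectivity alone: O1 and C8a are already locked in ring C, attack from C8 on the ester would need a four-membered ring, and acylation on oxygen or at C3 as well as O-lactonisation of the C7 enolate are reversed by LiOMe, so material should funnel to the 6-prenyl isomer only. Addition of base at C6–H of the pyranone (C2 of the isoflavone) is held back because 15 meets the hindered amide at −78 °C and stays anionic from then on.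

**Step 11**
Reactants: 20 3'-O-MOM gancaonin H
Product: 21 gancaonin H
Conditions: conc. HCl (cat.), MeOH–THF, 20 → 40 °C
Reagents that add atoms: none
Why: Acid-catalysed transacetalisation of a phenolic MOM ether to dimethoxymethane should outrun protonation of the trisubstituted alkene in dilute acid near room temperature, conditions commonly applied to MOM-protected ortho-prenylphenols and dimethylchromenes.

**Compound list**

| No. | Name | SMILES | Role |
|---|---|---|---|
| 1 | 5-bromosalicylaldehyde | O=Cc1cc(Br)ccc1O | starting material |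
| 2 | 3-chloro-3-methylbut-1-yne | C#CC(C)(C)Cl | starting material |
| 3 | 5-bromo-2-[(2-methylbut-3-yn-2-yl)oxy]benzaldehyde | O=Cc1cc(Br)ccc1OC(C)(C)C#C | intermediate |
| 4 | 5-bromo-2-[(2-methylbut-3-yn-2-yl)oxy]phenyl formate | O=COc1cc(Br)ccc1OC(C)(C)C#C | intermediate (not isolated) |
| 5 | 5-bromo-2-[(2-methylbut-3-yn-2-yl)oxy]phenol | Oc1cc(Br)ccc1OC(C)(C)C#C | intermediate |
| 6 | 4-bromo-2-(methoxymethoxy)-1-[(2-methylbut-3-yn-2-yl)oxy]benzene | COCOc1cc(Br)ccc1OC(C)(C)C#C | intermediate |
| 7 | 4-bromo-2-(methoxymethoxy)-6-(3-methylbuta-1,2-dien-1-yl)phenol | COCOc1cc(Br)cc(C=C=C(C)C)c1O | intermediate (not isolated) |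
| 8 | 6-bromo-8-(methoxymethoxy)-2,2-dimethyl-2H-chromene | COCOc1cc(Br)cc2c1OC(C)(C)C=C2 | intermediate |
| 9 | ethyl [8-(methoxymethoxy)-2,2-dimethyl-2H-chromen-6-yl]acetate | CCOC(=O)Cc1cc(OCOC)c2c(c1)C=CC(C)(C)O2 | intermediate |
| 10 | [8-(methoxymethoxy)-2,2-dimethyl-2H-chromen-6-yl]acetic acid | OC(=O)Cc1cc(OCOC)c2c(c1)C=CC(C)(C)O2 | intermediate |
| 11 | methyl acetoacetate | CC(=O)CC(=O)OC | starting material |
| 12 | [8-(methoxymethoxy)-2,2-dimethyl-2H-chromen-6-yl]acetyl chloride | ClC(=O)Cc1cc(OCOC)c2c(c1)C=CC(C)(C)O2 | intermediate (not isolated) |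
| 13 | methyl 2-acetyl-4-[8-(methoxymethoxy)-2,2-dimethyl-2H-chromen-6-yl]-3-oxobutanoate | COC(=O)C(C(C)=O)C(=O)Cc1cc(OCOC)c2c(c1)C=CC(C)(C)O2 | intermediate |
| 14 | methyl 2-acetyl-5-(dimethylamino)-4-[8-(methoxymethoxy)-2,2-dimethyl-2H-chromen-6-yl]-3-oxopent-4-enoate (push–pull alkene, geometry labile) | COC(=O)C(C(C)=O)C(=O)C(=CN(C)C)c1cc(OCOC)c2c(c1)C=CC(C)(C)O2 | intermediate (not isolated) |
| 15 | methyl 5-[8-(methoxymethoxy)-2,2-dimethyl-2H-chromen-6-yl]-2-methyl-4-oxo-4H-pyran-3-carboxylate | Cc1occ(-c2cc(OCOC)c3c(c2)C=CC(C)(C)O3)c(=O)c1C(=O)OC | intermediate |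
| 16 | 2-methylbut-3-en-2-ol | C=CC(C)(C)O | starting material |
| 17 | 3-[(1-methoxyethenyl)oxy]-3-methylbut-1-ene | C=CC(C)(C)OC(=C)OC | intermediate (not isolated) |
| 18 | methyl 5-methylhex-4-enoate | COC(=O)CCC=C(C)C | intermediate |
| 19 | methyl 5-[8-(methoxymethoxy)-2,2-dimethyl-2H-chromen-6-yl]-2-(6-methyl-2-oxohept-5-en-1-yl)-4-oxo-4H-pyran-3-carboxylate | COC(=O)c1c(CC(=O)CCC=C(C)C)occ(-c2cc(OCOC)c3c(c2)C=CC(C)(C)O3)c1=O | intermediate (not isolated) |
| 20 | 3'-O-MOM gancaonin H | CC(C)=CCc1c(O)cc2occ(-c3cc(OCOC)c4c(c3)C=CC(C)(C)O4)c(=O)c2c1O | intermediate |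
| 21 | gancaonin H | CC(C)=CCc1c(O)cc2occ(-c3cc(O)c4c(c3)C=CC(C)(C)O4)c(=O)c2c1O | target |

**Total step count:** 11. **Longest linear sequence:** 10 (steps 1–8, 10, 11).

**Steps most likely to fail**

1. **Step 10.**
   - *What may go wrong:* The doubly stabilised lateral carbanion may add too slowly to an unactivated methyl ester, so that proton transfer, enolisation and self-condensation of the ester take over. The C7 enolate may be diverted into O-acylation (enol-lactone formation), so that the sequence stalls before C5–C6 closure. Amide or methoxide may add at C6–H of the pyranone and open ring C.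
   - *Fallback (sets out from 15 and 18, comes back at 20):* The two bond formations are separated and an activated acyl donor is used. Ester 18 is saponified with LiOH to 5-methylhex-4-enoic acid F1. This is coupled with 1H-benzotriazole and DCC to 1-(1H-benzotriazol-1-yl)-5-methylhex-4-en-1-one F2. The lithium carbanion of 15 (LiN(SiMe3)2, THF, −78 °C) is C-acylated by F2 at low temperature, a known ketone synthesis from enolates and from lateral carbanions of methyl heteroarenes, and 19 is now isolated. In a second flask 19 is converted into its dianion with LiN(i-Pr)2 (2.5 equiv, THF, −78 → 0 °C). It should close by the known Dieckmann-type cyclisation of 2-(2-oxoalkyl)aryl esters to 1,3-dihydroxyarenes, giving 20.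

2. **Step 8.**
   - *What may go wrong:* The amide acetal may methylate the very acidic tricarbonyl enol. Condensation may occur at the acetyl methyl group or at the activated methyl group of the product. Liberated dimethylamine or methanol may cause deacetylation.
   - *Fallback (sets out from 9 and 11, comes back at 15):* The one-carbon unit is installed before the tricarbonyl system exists.
     - Ester 9 undergoes crossed Claisen formylation (HCO2Et, NaH, THF) to ethyl 3-hydroxy-2-[8-(methoxymethoxy)-2,2-dimethyl-2H-chromen-6-yl]prop-2-enoate F3.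
     - O-methylation (Me2SO4, K2CO3, acetone) gives the β-methoxyacrylate ester F4, and saponification (LiOH) gives the β-methoxyacrylic acid F5.
     - Me2C=C(Cl)NMe2 converts F5 into the β-methoxyacryloyl chloride F6.
     - F6 acylates the magnesium enolate of 11 (MgCl2, pyridine) to the methoxymethylene tricarbonyl compound F7.
     - F7 should close in the flask by conjugate addition of the acetyl enol oxygen and loss of methanol to give 15.

3. **Step 11.**
   - *What may go wrong:* Acid may cyclise the C6 prenyl group onto the 5- or 7-hydroxyl (chroman formation), hydrate the alkene, or degrade the chromene.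
   - *Fallback (sets out from 15, comes back at 21):* The acid step is moved in front of the annulation, where no ortho-prenylphenol exists. Pyranone 15 is deprotected (HCl cat., MeOH) to methyl 5-(8-hydroxy-2,2-dimethyl-2H-chromen-6-yl)-2-methyl-4-oxo-4H-pyran-3-carboxylate F8. F8 is annulated with 18 as in step 10, with one further equivalent of LiN(i-Pr)2 in the first charge to carry the phenol as a spectator lithium phenoxide. The sequence passes through the phenolic keto ester F9 and should give 21 directly after the AcOH quench, so the finished target never meets mineral acid.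

**Further compounds**
F1 | step 10 | 5-methylhex-4-enoic acid | OC(=O)CCC=C(C)C
F2 | step 10 | 1-(1H-benzotriazol-1-yl)-5-methylhex-4-en-1-one | O=C(CCC=C(C)C)n1nnc2ccccc21
F3 | step 8 | ethyl 3-hydroxy-2-[8-(methoxymethoxy)-2,2-dimethyl-2H-chromen-6-yl]prop-2-enoate (enol of the formyl ester, geometry labile) | CCOC(=O)C(=CO)c1cc(OCOC)c2c(c1)C=CC(C)(C)O2
F4 | step 8 | ethyl 3-methoxy-2-[8-(methoxymethoxy)-2,2-dimethyl-2H-chromen-6-yl]prop-2-enoate (alkene geometry not controlled, lost on ring closure) | CCOC(=O)C(=COC)c1cc(OCOC)c2c(c1)C=CC(C)(C)O2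
F5 | step 8 | 3-methoxy-2-[8-(methoxymethoxy)-2,2-dimethyl-2H-chromen-6-yl]prop-2-enoic acid | OC(=O)C(=COC)c1cc(OCOC)c2c(c1)C=CC(C)(C)O2
F6 | step 8 | 3-methoxy-2-[8-(methoxymethoxy)-2,2-dimethyl-2H-chromen-6-yl]prop-2-enoyl chloride | ClC(=O)C(=COC)c1cc(OCOC)c2c(c1)C=CC(C)(C)O2
F7 | step 8 | methyl 2-acetyl-5-methoxy-4-[8-(methoxymethoxy)-2,2-dimethyl-2H-chromen-6-yl]-3-oxopent-4-enoate | COC(=O)C(C(C)=O)C(=O)C(=COC)c1cc(OCOC)c2c(c1)C=CC(C)(C)O2
F8 | step 11 | methyl 5-(8-hydroxy-2,2-dimethyl-2H-chromen-6-yl)-2-methyl-4-oxo-4H-pyran-3-carboxylate | Cc1occ(-c2cc(O)c3c(c2)C=CC(C)(C)O3)c(=O)c1C(=O)OC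
F9 | step 11 | methyl 5-(8-hydroxy-2,2-dimethyl-2H-chromen-6-yl)-2-(6-methyl-2-oxohept-5-en-1-yl)-4-oxo-4H-pyran-3-carboxylate | COC(=O)c1c(CC(=O)CCC=C(C)C)occ(-c2cc(O)c3c(c2)C=CC(C)(C)O3)c1=O
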